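**Strategy.** Everything rests on cutting ring C of the flavanone unit into two three-atom pieces, C4–C4a–C8a and C3–C2–O1. The key step exploits that C4 and O1 sit on adjacent ring-A carbons and that C8–H lies between C8a and the C7 oxygen: C4 is carried as a lithiated 1,3-dithiane (polarity reversal) next to a C8a bromide, and C3–C2–O1 as an (R)-aryloxirane. In one flask the dithiane anion opens the oxirane at CH2 (C3–C4) and the alkoxide closes onto the aryne formed from C8a–Br and C8–H (O1–C8a). The base-stable dithioketal then permits copper-mediated union with a preformed iodoflavone before unmasking and debenzylation.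

Key step: step 7

Remark on the chemistry: atom labels follow flavanone numbering (O1, C2, C3, C4, C4a, C5–C8, C8a). Assumption: 1-[2,4-bis(benzyloxy)-6-hydroxyphenyl]ethan-1-one and 2-bromo-1-[4-(benzyloxy)phenyl]ethan-1-one are taken as purchasable materials.

**Step 1**
Reactants: 1 4-bromo-2,6-difluorobenzaldehyde
Product: 2 4-bromo-2,6-bis(benzyloxy)benzaldehyde
Conditions: BnOH (2.5 equiv), KOtBu (2.4 equiv), DMF, 0 → 60 °C
Reagents that add atoms: benzyl alcohol, OCc1ccccc1
Why: Both fluorides are ortho to the formyl group and should be displaced by benzyl oxide in a twofold nucleophilic aromatic substitution (SNAr), while the para bromide, a much poorer leaving group, should stay in place.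

**Step 2**
Reactants: 2 4-bromo-2,6-bis(benzyloxy)benzaldehyde
Product: 4 4-bromo-2,6-bis(benzyloxy)phenol, via aryl formate 3 (not isolated)
Conditions: mCPBA, CH2Cl2, 0 °C → rt; then K2CO3, MeOH, rt
Reagents that add atoms: 3-chloroperbenzoic acid (mCPBA), O=C(OO)c1cccc(Cl)c1
Why: Baeyer–Villiger (Dakin-type) oxidation of the electron-rich 2,6-dialkoxybenzaldehyde should proceed with aryl migration to the formate, whose methanolysis frees the phenol oxygen that becomes the C6 oxygen.

**Step 3**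
Reactants: 4 4-bromo-2,6-bis(benzyloxy)phenol
Product: 5 6-bromo-2,4-bis(benzyloxy)-3-hydroxybenzaldehyde
Conditions: POCl3, DMF, 0 → 80 °C; then aq. NaOAc
Reagents that add atoms: N,N-dimethylformamide, CN(C)C=O; water, O
Why: Vilsmeier–Haack formylation can only occur at the two equivalent free positions, each ortho and para to a benzyloxy group, so a single aldehyde (the future C4) is expected next to the bromide.

**Step 4**
Reactants: 5 6-bromo-2,4-bis(benzyloxy)-3-hydroxybenzaldehyde
Product: 6 2-[6-bromo-2,4-bis(benzyloxy)-3-hydroxyphenyl]-1,3-dithiane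
Conditions: HS(CH2)3SH, BF3·OEt2 (cat.), CH2Cl2, 0 °C → rt
Reagents that add atoms: propane-1,3-dithiol, SCCCS
Why: Lewis-acid-catalysed dithioacetalisation of the aldehyde gives the 2-aryl-1,3-dithiane that serves as the acyl-anion equivalent (Corey–Seebach reagent).

**Step 5**
Reactants: 6 2-[6-bromo-2,4-bis(benzyloxy)-3-hydroxyphenyl]-1,3-dithiane
Product: 7 2-[6-bromo-2,4-bis(benzyloxy)-3-(tert-butyldimethylsilyloxy)phenyl]-1,3-dithiane
Conditions: TBSCl, imidazole, DMF, rt
Reagents that add atoms: tert-butyldimethylsilyl chloride (TBSCl), C[Si](C)(Cl)C(C)(C)C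
Why: Standard silyl ether formation masks the acidic phenol so that only the dithiane C–H is deprotonated in step 7.

**Step 6**
Reactants: 8 2-bromo-1-[4-(benzyloxy)phenyl]ethan-1-one
Product: 10 (R)-2-[4-(benzyloxy)phenyl]oxirane, via bromohydrin 9 (not isolated)
Conditions: (R)-2-methyl-CBS-oxazaborolidine (10 mol %), BH3·SMe2, THF, 0 °C; MeOH; then 2 M NaOH, rt
Reagents that add atoms: none
Why: Corey–Bakshi–Shibata reduction with the (R)-oxazaborolidine should deliver hydride to the face that gives the (R)-bromohydrin (as for phenacyl halides), and Williamson closure by attack of the alkoxide on CH2Br forms the oxirane without touching the stereocentre.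

**Step 7**
Reactants: 7 2-[6-bromo-2,4-bis(benzyloxy)-3-(tert-butyldimethylsilyloxy)phenyl]-1,3-dithiane; 10 (R)-2-[4-(benzyloxy)phenyl]oxirane
Product: 13 (2'S)-5',7'-bis(benzyloxy)-2'-[4-(benzyloxy)phenyl]-6'-(tert-butyldimethylsilyloxy)spiro[1,3-dithiane-2,4'-chromane], via lithium alkoxide 11 (not isolated), via aryne 12 (not isolated)
Conditions: LiN(iPr)2 (1.05 equiv), THF, −78 °C; 10 (1.2 equiv), −78 → 0 °C; then lithium 2,2,6,6-tetramethylpiperidide (2.2 equiv), −78 → −20 °C; aq. NH4Cl
Reagents that add atoms: none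
Why: Deprotonation of 7 gives the 2-lithio-1,3-dithiane, which should open oxirane 10 by SN2 attack at the unsubstituted CH2 (C3–C4 bond) to give alkoxide 11; the second amide base then removes the only ring-A hydrogen (C8–H, between Br and OBn), loss of LiBr gives aryne 12, and the tethered alkoxide adds to the former C–Br carbon (O1–C8a bond). The closest known reaction types are the Corey–Seebach dithiane/epoxide coupling and the intramolecular trapping of arynes by tethered alkoxides. Ring C closes by a 6-exo-dig addition to the aryne, helped by the gem-disubstitution at the dithiane carbon. No stereocentre is created: C2 is the oxirane carbon of 10, whose C–O bond is never broken, so its configuration is carried over unchanged (the descriptor changes from R to S only because the CIP priorities change). The step needs terminal rather than benzylic oxirane opening (secured by the bulky, soft dithiane anion under non-Lewis-acidic conditions), lithiation of the dithiane C–H before the aryl C–H (secured by its far higher acidity and the staged addition of base), and alkoxide attack at the proximal aryne carbon (secured by the tether length and by the C7 benzyloxy group, which places the aryl anion ortho to oxygen).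

**Step 8**
Reactants: 14 1-[2,4-bis(benzyloxy)-6-hydroxyphenyl]ethan-1-one; 15 4-iodobenzaldehyde
Product: 16 (E)-1-[2,4-bis(benzyloxy)-6-hydroxyphenyl]-3-(4-iodophenyl)prop-2-en-1-one
Conditions: KOH, EtOH/THF, rt
Reagents that add atoms: none
Why: Claisen–Schmidt aldol condensation of the 2'-hydroxyacetophenone with the non-enolisable aldehyde should give the (E)-2'-hydroxychalcone.

**Step 9**
Reactants: 16 (E)-1-[2,4-bis(benzyloxy)-6-hydroxyphenyl]-3-(4-iodophenyl)prop-2-en-1-one
Product: 17 5,7-bis(benzyloxy)-2-(4-iodophenyl)-4H-chromen-4-one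
Conditions: I2 (10 mol %), DMSO, 130 °C
Reagents that add atoms: none
Why: Iodine-catalysed oxidative cyclisation in DMSO (oxa-Michael addition, iodination and loss of HI, with DMSO as terminal oxidant) is the standard conversion of 2'-hydroxychalcones into flavones and should leave the aryl iodide untouched.

**Step 10**
Reactants: 13 (2'S)-5',7'-bis(benzyloxy)-2'-[4-(benzyloxy)phenyl]-6'-(tert-butyldimethylsilyloxy)spiro[1,3-dithiane-2,4'-chromane]; 17 5,7-bis(benzyloxy)-2-(4-iodophenyl)-4H-chromen-4-one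
Product: 19 5,7-bis(benzyloxy)-2-[4-({(2'S)-5',7'-bis(benzyloxy)-2'-[4-(benzyloxy)phenyl]spiro[1,3-dithiane-2,4'-chroman]-6'-yl}oxy)phenyl]-4H-chromen-4-one, via caesium phenoxide 18 (not isolated)
Conditions: CuI (10 mol %), picolinic acid (20 mol %), CsF (3 equiv), DMSO, 90 °C, argon
Reagents that add atoms: none
Why: Fluoride cleaves the aryl silyl ether to the caesium phenoxide, which should undergo ligand-accelerated Ullmann diaryl ether coupling with the aryl iodide, and with C4 still a dithioketal there is no enolisable ketone through which base could open ring C or racemise C2.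

**Step 11**
Reactants: 19 (the dithioketal-protected biflavonoid from step 10)
Product: 20 (2S)-5,7-bis(benzyloxy)-2-[4-(benzyloxy)phenyl]-6-{4-[5,7-bis(benzyloxy)-4-oxo-4H-chromen-2-yl]phenoxy}chroman-4-one
Conditions: MeI, CaCO3, MeCN/H2O (4:1), 45 °C
Reagents that add atoms: water, O
Why: S-Methylation turns the dithiane into a leaving group and buffered hydrolysis (alkylative dithiane cleavage) should release the C4 ketone under near-neutral conditions that neither open the flavanone ring nor racemise C2.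

**Step 12**
Reactants: 20 (the penta-O-benzyl biflavonoid)
Product: 21 (2S)-6-[4-(5,7-dihydroxy-4-oxo-4H-chromen-2-yl)phenoxy]-5,7-dihydroxy-2-(4-hydroxyphenyl)chroman-4-one (CNP0206535.1)
Conditions: H2 (1 atm), 10% Pd/C, EtOAc/MeOH, rt
Reagents that add atoms: none
Why: Hydrogenolysis of the five benzyl ethers over palladium on carbon under neutral conditions should free all phenols without base- or acid-induced ring opening at C2 and without reducing the flavone double bond.

**Compound list**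

1 | 4-bromo-2,6-difluorobenzaldehyde | O=Cc1c(F)cc(Br)cc1F | starting material
2 | 4-bromo-2,6-bis(benzyloxy)benzaldehyde | O=Cc1c(OCc2ccccc2)cc(Br)cc1OCc1ccccc1 | intermediate
3 | 4-bromo-2,6-bis(benzyloxy)phenyl formate (not isolated) | O=COc1c(OCc2ccccc2)cc(Br)cc1OCc1ccccc1 | intermediate
4 | 4-bromo-2,6-bis(benzyloxy)phenol | Oc1c(OCc2ccccc2)cc(Br)cc1OCc1ccccc1 | intermediate
5 | 6-bromo-2,4-bis(benzyloxy)-3-hydroxybenzaldehyde | O=Cc1c(Br)cc(OCc2ccccc2)c(O)c1OCc1ccccc1 | intermediate
6 | 2-[6-bromo-2,4-bis(benzyloxy)-3-hydroxyphenyl]-1,3-dithiane | Oc1c(OCc2ccccc2)cc(Br)c(C2SCCCS2)c1OCc1ccccc1 | intermediate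
7 | 2-[6-bromo-2,4-bis(benzyloxy)-3-(tert-butyldimethylsilyloxy)phenyl]-1,3-dithiane | CC(C)(C)[Si](C)(C)Oc1c(OCc2ccccc2)cc(Br)c(C2SCCCS2)c1OCc1ccccc1 | intermediate
8 | 2-bromo-1-[4-(benzyloxy)phenyl]ethan-1-one | O=C(CBr)c1ccc(OCc2ccccc2)cc1 | starting material
9 | (R)-2-bromo-1-[4-(benzyloxy)phenyl]ethan-1-ol (not isolated) | O[C@@H](CBr)c1ccc(OCc2ccccc2)cc1 | intermediate
10 | (R)-2-[4-(benzyloxy)phenyl]oxirane | C1[C@H](O1)c1ccc(OCc2ccccc2)cc1 | intermediate
11 | lithium (S)-1-[4-(benzyloxy)phenyl]-2-{2-[6-bromo-2,4-bis(benzyloxy)-3-(tert-butyldimethylsilyloxy)phenyl]-1,3-dithian-2-yl}ethan-1-olate (not isolated) | [Li+].[O-][C@@H](CC1(SCCCS1)c1c(Br)cc(OCc2ccccc2)c(O[Si](C)(C)C(C)(C)C)c1OCc1ccccc1)c1ccc(OCc2ccccc2)cc1 | intermediate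
12 | lithium (S)-1-[4-(benzyloxy)phenyl]-2-{2-[2,4-bis(benzyloxy)-3-(tert-butyldimethylsilyloxy)-5,6-didehydrophenyl]-1,3-dithian-2-yl}ethan-1-olate, the aryne (not isolated) | [Li+].[O-][C@@H](CC1(SCCCS1)C1=C(OCc2ccccc2)C(O[Si](C)(C)C(C)(C)C)=C(OCc2ccccc2)C#C1)c1ccc(OCc2ccccc2)cc1 | intermediate
13 | (2'S)-5',7'-bis(benzyloxy)-2'-[4-(benzyloxy)phenyl]-6'-(tert-butyldimethylsilyloxy)spiro[1,3-dithiane-2,4'-chromane] | S1CCCSC12C[C@@H](c3ccc(OCc4ccccc4)cc3)Oc3cc(OCc4ccccc4)c(O[Si](C)(C)C(C)(C)C)c(OCc4ccccc4)c32 | intermediate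
14 | 1-[2,4-bis(benzyloxy)-6-hydroxyphenyl]ethan-1-one | CC(=O)c1c(O)cc(OCc2ccccc2)cc1OCc1ccccc1 | starting material
15 | 4-iodobenzaldehyde | O=Cc1ccc(I)cc1 | starting material
16 | (E)-1-[2,4-bis(benzyloxy)-6-hydroxyphenyl]-3-(4-iodophenyl)prop-2-en-1-one | O=C(/C=C/c1ccc(I)cc1)c1c(O)cc(OCc2ccccc2)cc1OCc1ccccc1 | intermediate
17 | 5,7-bis(benzyloxy)-2-(4-iodophenyl)-4H-chromen-4-one | O=c1cc(-c2ccc(I)cc2)oc2cc(OCc3ccccc3)cc(OCc3ccccc3)c12 | intermediate
18 | caesium (2'S)-5',7'-bis(benzyloxy)-2'-[4-(benzyloxy)phenyl]spiro[1,3-dithiane-2,4'-chroman]-6'-olate (not isolated) | S1CCCSC12C[C@@H](c3ccc(OCc4ccccc4)cc3)Oc3cc(OCc4ccccc4)c([O-])c(OCc4ccccc4)c32.[Cs+] | intermediate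
19 | 5,7-bis(benzyloxy)-2-[4-({(2'S)-5',7'-bis(benzyloxy)-2'-[4-(benzyloxy)phenyl]spiro[1,3-dithiane-2,4'-chroman]-6'-yl}oxy)phenyl]-4H-chromen-4-one | S1CCCSC12C[C@@H](c3ccc(OCc4ccccc4)cc3)Oc3cc(OCc4ccccc4)c(Oc4ccc(-c5cc(=O)c6c(OCc7ccccc7)cc(OCc7ccccc7)cc6o5)cc4)c(OCc4ccccc4)c32 | intermediate
20 | (2S)-5,7-bis(benzyloxy)-2-[4-(benzyloxy)phenyl]-6-{4-[5,7-bis(benzyloxy)-4-oxo-4H-chromen-2-yl]phenoxy}chroman-4-one | O=C1C[C@@H](c2ccc(OCc3ccccc3)cc2)Oc2cc(OCc3ccccc3)c(Oc3ccc(-c4cc(=O)c5c(OCc6ccccc6)cc(OCc6ccccc6)cc5o4)cc3)c(OCc3ccccc3)c21 | intermediate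
21 | (2S)-6-[4-(5,7-dihydroxy-4-oxo-4H-chromen-2-yl)phenoxy]-5,7-dihydroxy-2-(4-hydroxyphenyl)chroman-4-one | O=C1C[C@@H](c2ccc(O)cc2)Oc2cc(O)c(Oc3ccc(-c4cc(=O)c5c(O)cc(O)cc5o4)cc3)c(O)c21 | target

**Step count**

Total steps: 12. Longest linear sequence: 9 steps (1, 2, 3, 4, 5, 7, 10, 11, 12).

**Steps most likely to fail**

Step 7. What may go wrong: premature aryne formation if the amide base removes the ring C8–H before the dithiane C–H; benzylic instead of terminal opening of the electron-rich oxirane; or capture of the aryne by amide instead of the tethered alkoxide. The fallback sets out from 7 and 10 and comes back at 13. Only the first stage is run (LiN(iPr)2, THF, −78 → 0 °C, aqueous work-up) and the alcohol (S)-1-[4-(benzyloxy)phenyl]-2-{2-[6-bromo-2,4-bis(benzyloxy)-3-(tert-butyldimethylsilyloxy)phenyl]-1,3-dithian-2-yl}ethan-1-ol F1 is isolated. Ring C is then closed by a palladium-catalysed intramolecular aryl ether formation (Buchwald–Hartwig C–O coupling: Pd(OAc)2, 2-(di-tert-butylphosphino)-1,1'-binaphthyl, Cs2CO3, toluene, 80 °C). This runs by oxidative addition of zerovalent palladium into the C8a–Br bond, alkoxide exchange and reductive elimination, and should retain the carbinol configuration.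

Step 10. What may go wrong: slow coupling of the doubly ortho-substituted phenoxide and sequestration of copper by the dithioketal sulfur atoms, so that desilylated material accumulates. The fallback sets out from 13 and comes back at 19, and builds the flavone on the dithioketal platform without any oxidant. Bu4NF (THF, 0 °C) gives the phenol (2'S)-5',7'-bis(benzyloxy)-2'-[4-(benzyloxy)phenyl]spiro[1,3-dithiane-2,4'-chroman]-6'-ol F2. SNAr with ethyl 4-fluorobenzoate (Cs2CO3, DMSO, 110 °C) gives ethyl 4-({(2'S)-5',7'-bis(benzyloxy)-2'-[4-(benzyloxy)phenyl]spiro[1,3-dithiane-2,4'-chroman]-6'-yl}oxy)benzoate F3. Claisen condensation of F3 with the dianion of 14 (LiN(SiMe3)2, THF, −78 °C → rt) gives 1-[2,4-bis(benzyloxy)-6-hydroxyphenyl]-3-[4-({(2'S)-5',7'-bis(benzyloxy)-2'-[4-(benzyloxy)phenyl]spiro[1,3-dithiane-2,4'-chroman]-6'-yl}oxy)phenyl]propane-1,3-dione F4. Acid-catalysed cyclodehydration (p-TsOH, toluene, 80 °C) then gives 19.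

Step 12. What may go wrong: over-reduction of the flavone C2=C3 bond or of a C4 carbonyl, or stalling of the catalyst by sulfur traces carried over from step 11. The fallback goes from 20 directly to 21 by Lewis-acid debenzylation with a cation scavenger (BCl3, pentamethylbenzene, CH2Cl2, −78 °C) and makes no new compound.

**Further compounds**

F1 | step 7 | (S)-1-[4-(benzyloxy)phenyl]-2-{2-[6-bromo-2,4-bis(benzyloxy)-3-(tert-butyldimethylsilyloxy)phenyl]-1,3-dithian-2-yl}ethan-1-ol | O[C@@H](CC1(SCCCS1)c1c(Br)cc(OCc2ccccc2)c(O[Si](C)(C)C(C)(C)C)c1OCc1ccccc1)c1ccc(OCc2ccccc2)cc1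
F2 | step 10 | (2'S)-5',7'-bis(benzyloxy)-2'-[4-(benzyloxy)phenyl]spiro[1,3-dithiane-2,4'-chroman]-6'-ol | S1CCCSC12C[C@@H](c3ccc(OCc4ccccc4)cc3)Oc3cc(OCc4ccccc4)c(O)c(OCc4ccccc4)c32
F3 | step 10 | ethyl 4-({(2'S)-5',7'-bis(benzyloxy)-2'-[4-(benzyloxy)phenyl]spiro[1,3-dithiane-2,4'-chroman]-6'-yl}oxy)benzoate | S1CCCSC12C[C@@H](c3ccc(OCc4ccccc4)cc3)Oc3cc(OCc4ccccc4)c(Oc4ccc(C(=O)OCC)cc4)c(OCc4ccccc4)c32
F4 | step 10 | 1-[2,4-bis(benzyloxy)-6-hydroxyphenyl]-3-[4-({(2'S)-5',7'-bis(benzyloxy)-2'-[4-(benzyloxy)phenyl]spiro[1,3-dithiane-2,4'-chroman]-6'-yl}oxy)phenyl]propane-1,3-dione | S1CCCSC12C[C@@H](c3ccc(OCc4ccccc4)cc3)Oc3cc(OCc4ccccc4)c(Oc4ccc(C(=O)CC(=O)c5c(O)cc(OCc6ccccc6)cc5OCc5ccccc5)cc4)c(OCc4ccccc4)c32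
F0 | step 12 | none | none
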